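**Retrosynthetic overview**

- The last steps are hydrogenolysis of three benzyl ethers and reduction of a diaryl ketone to the bridging CH2 (hydride, then silane/acid, which also removes the ring B MOM group).
- The strategy rests on ring C: bridge carbon C6 sits between the methoxy-bearing C5 and the chain-bearing C1, with the hydroxyl on C3 para to the bridge. This is the pattern a 1,1-dimethoxy-3-silyloxybutadiene gives with a β-alkyl ynone, so ring C is made by a [4+2] benzannulation forming C5–C6 and C1–C2.
- The ynone comes from lithiation of the ring A–B bibenzyl between its OMOM and OMe groups and acylation with an alkynyl Weinreb amide that carries ring D.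
- The bibenzyl comes from a Wittig reaction and diimide reduction; the Weinreb ynamide from a benzylic bromide and lithiated silylpropyne; the diene from acetyl chloride and 1,1-dichloroethene.
- Rings A, B and D are bought as arenes; ring C is the only ring formed (step 14).

Key step: step 14

Remark 1: the target has no stereocentre or other stereogenic element, so the achiral compound itself is the required product and no step needs stereocontrol. The one stereocentre met in transit (the carbinol carbon of 32) is carried as a racemate and erased in step 17.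

Remark 2: the diene is made from 4,4-dimethoxybut-3-en-2-one and not from an acetoacetate ester. An acetoacetate-derived 1-alkoxy-1,3-bis(silyloxy)diene would deliver both ring C oxygens as free hydroxyls and lose their differentiation.

**Route**

Step 1
Reactants: 1 4-(benzyloxy)-3-methoxybenzaldehyde (O-benzylvanillin)
Product: 2 [4-(benzyloxy)-3-methoxyphenyl]methanol
Conditions: NaBH4, MeOH/THF, 0 °C
Reagents that add atoms: none
Why: Borohydride reduction of an aromatic aldehyde gives the benzylic alcohol cleanly and leaves the aryl benzyl ether untouched.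

Step 2
Reactants: 2 [4-(benzyloxy)-3-methoxyphenyl]methanol
Product: 3 {[4-(benzyloxy)-3-methoxyphenyl]methyl}triphenylphosphonium bromide
Conditions: PPh3·HBr, MeCN, reflux
Reagents that add atoms: triphenylphosphine hydrobromide, [Br-].c1ccc(cc1)[PH+](c1ccccc1)c1ccccc1
Why: The p-alkoxybenzylic alcohol ionises under the mildly acidic salt and is trapped by triphenylphosphine (direct phosphonium salt formation from a benzylic alcohol), so no separate halide is needed.

Step 3
Reactants: 4 3-hydroxy-5-methoxybenzaldehyde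
Product: 5 3-methoxy-5-(methoxymethoxy)benzaldehyde
Conditions: MOMCl, i-Pr2NEt, CH2Cl2, 0 °C to rt
Reagents that add atoms: chloromethyl methyl ether, COCCl
Why: O-Alkylation of the phenol with MOMCl and Hünig's base installs the acetal that later directs lithiation between the two ring B oxygens.

Step 4
Reactants: 3 {[4-(benzyloxy)-3-methoxyphenyl]methyl}triphenylphosphonium bromide; 5 3-methoxy-5-(methoxymethoxy)benzaldehyde
Product: 7 1-(benzyloxy)-2-methoxy-4-{2-[3-methoxy-5-(methoxymethoxy)phenyl]ethenyl}benzene (E/Z mixture), via phosphonium ylide 6 (not isolated)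
Conditions: KOtBu, THF, 0 °C; then 5, 0 °C to rt
Reagents that add atoms: none
Why: Wittig olefination of the semi-stabilised benzylic ylide with the aryl aldehyde should give the stilbene as an E/Z mixture, both isomers converging in the next step.

Step 5
Reactants: 7 1-(benzyloxy)-2-methoxy-4-{2-[3-methoxy-5-(methoxymethoxy)phenyl]ethenyl}benzene
Product: 8 1-(benzyloxy)-2-methoxy-4-{2-[3-methoxy-5-(methoxymethoxy)phenyl]ethyl}benzene (ring A–B bibenzyl)
Conditions: TsNHNH2 (excess, in portions), NaOAc, THF/H2O, reflux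
Reagents that add atoms: none
Why: Diimide generated from tosylhydrazide transfers two hydrogens to the stilbene C=C in a concerted step and cannot hydrogenolyse the benzyl ether or cleave the MOM acetal.

Step 6
Reactants: 9 [3-(benzyloxy)phenyl]methanol
Product: 10 1-(benzyloxy)-3-(bromomethyl)benzene
Conditions: PBr3, Et2O, 0 °C
Reagents that add atoms: phosphorus tribromide, BrP(Br)Br
Why: PBr3 converts the primary benzylic alcohol into the bromide by SN2 displacement of the intermediate phosphite, the aryl benzyl ether being inert.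

Step 7
Reactants: 10 1-(benzyloxy)-3-(bromomethyl)benzene; 11 trimethyl(prop-1-yn-1-yl)silane
Product: 13 {4-[3-(benzyloxy)phenyl]but-1-yn-1-yl}trimethylsilane, via lithiated silylpropyne 12 (not isolated)
Conditions: 11, n-BuLi, THF, –78 to –20 °C; then 10, –78 to 0 °C
Reagents that add atoms: none
Why: Propargylic lithiation of the silylpropyne and SN2 alkylation with the benzylic bromide should give the homopropargyl arene, the silyl group steering attack to the propargylic and not the allenic terminus.

Step 8
Reactants: 13 {4-[3-(benzyloxy)phenyl]but-1-yn-1-yl}trimethylsilane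
Product: 14 1-(benzyloxy)-3-(but-3-yn-1-yl)benzene
Conditions: K2CO3 (cat.), MeOH, rt
Reagents that add atoms: none
Why: Base-catalysed methanolysis cleaves the alkynyl C–Si bond (protodesilylation) under conditions that affect nothing else in the molecule.

Step 9
Reactants: 14 1-(benzyloxy)-3-(but-3-yn-1-yl)benzene; 15 N-methoxy-N-methylcarbamoyl chloride
Product: 17 5-[3-(benzyloxy)phenyl]-N-methoxy-N-methylpent-2-ynamide, via lithium acetylide 16 (not isolated)
Conditions: n-BuLi, THF, –78 °C; then 15, –78 to 0 °C
Reagents that add atoms: none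
Why: Nucleophilic acyl substitution of the carbamoyl chloride by the lithium acetylide gives the alkynyl Weinreb amide in one operation.

Step 10
Reactants: 18 acetyl chloride; 19 1,1-dichloroethene
Product: 21 4,4-dichlorobut-3-en-2-one, via trichloroketone 20 (not isolated)
Conditions: AlCl3, CH2Cl2, 0 °C to rt; aq. work-up; distil (–HCl)
Reagents that add atoms: none
Why: Friedel–Crafts-type acylation of the dichloroalkene gives the β-trichloromethyl ketone, which loses HCl by E1cB-type elimination to the conjugated β,β-dichlorovinyl ketone.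

Step 11
Reactants: 21 4,4-dichlorobut-3-en-2-one
Product: 22 4,4-dimethoxybut-3-en-2-one
Conditions: NaOMe (2.1 equiv), MeOH, 0 °C to rt
Reagents that add atoms: sodium methoxide, [Na+].[O-]C
Why: Two successive addition–elimination steps at the β-carbon (vinylogous acyl substitution) replace both vinylic chlorides by methoxide to give the acyl ketene acetal.

Step 12
Reactants: 22 4,4-dimethoxybut-3-en-2-one
Product: 24 1,1-dimethoxy-3-(trimethylsilyloxy)buta-1,3-diene, via lithium dienolate 23 (not isolated)
Conditions: LDA, THF, –78 °C; TMSCl, –78 °C to rt; non-aqueous work-up, distil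
Reagents that add atoms: chlorotrimethylsilane, C[Si](C)(C)Cl
Why: Kinetic deprotonation of the methyl group, the only enolisable position, and O-silylation of the cross-conjugated enolate give the silyloxydiene (silyl enol ether formation).

Step 13
Reactants: 8 1-(benzyloxy)-2-methoxy-4-{2-[3-methoxy-5-(methoxymethoxy)phenyl]ethyl}benzene; 17 5-[3-(benzyloxy)phenyl]-N-methoxy-N-methylpent-2-ynamide
Product: 27 1-{4-[2-(4-(benzyloxy)-3-methoxyphenyl)ethyl]-2-methoxy-6-(methoxymethoxy)phenyl}-5-[3-(benzyloxy)phenyl]pent-2-yn-1-one, via aryllithium 25 (not isolated), via tetrahedral adduct 26 (not isolated)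
Conditions: n-BuLi, THF, 0 °C, 1 h; then 17, –78 to –20 °C; inverse quench into cold aq. NH4Cl/HCl (pH 2–3)
Reagents that add atoms: none
Why: Directed ortho-metalation takes place at the only ring position flanked by two oxygen directors (OMOM and OMe), and the aryllithium adds once to the Weinreb amide because the chelated tetrahedral adduct survives until the cold acidic quench, which also protonates the liberated amine before it can add to the ynone (Weinreb ketone synthesis).

Step 14
Reactants: 27 the ring A–B aryl ynone; 24 1,1-dimethoxy-3-(trimethylsilyloxy)buta-1,3-diene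
Product: 30 {4-[2-(4-(benzyloxy)-3-methoxyphenyl)ethyl]-2-methoxy-6-(methoxymethoxy)phenyl}{2-[2-(3-(benzyloxy)phenyl)ethyl]-4-hydroxy-6-methoxyphenyl}methanone, via cycloadduct 28 (not isolated), via aryl silyl ether 29 (not isolated)
Conditions: 24 (3 equiv, freshly distilled), toluene, 110 °C, sealed tube; then K2CO3 (cat.), MeOH, rt; aq. NH4Cl
Reagents that add atoms: none
Why: The electron-rich diene 24 and the electron-poor alkyne of 27 combine in a polarised, asynchronous [4+2] cycloaddition in which the CH2 terminus of the diene (a silyl enol ether and vinylogous ketene acetal carbon, largest HOMO coefficient) bonds to the β-carbon of the ynone (C1–C2 bond of ring C) and the ketene acetal carbon bonds to the α-carbon (C5–C6 bond), giving the 1,4-cyclohexadiene 28. Both bonds close ring C as a six-membered carbocycle in one intermolecular cycloaddition; 28 then loses methanol from its ketal carbon to become aromatic (29), and methanolysis of the aryl silyl ether frees the C3 hydroxyl of 30. The closest known reaction type is the Diels–Alder reaction of 1,1-dialkoxy-3-silyloxybutadienes with β-alkyl acetylenic esters and ketones, which gives 6-alkyl-4-hydroxy-2-methoxyaryl carbonyl compounds. No stereocentre is formed. The step needs regioselectivity, and this is secured by the matched polarisation of the partners: the alkyl-bearing β-carbon is the only electrophilic alkyne terminus and the unsubstituted CH2 is both the most nucleophilic and the least hindered diene terminus, so the methoxy group should end ortho and the hydroxyl para to the aroyl carbon. Chemoselectivity follows from the ynone being the only electron-poor π-bond in 27, and the neutral thermal conditions and the basic methanolysis leave the MOM and benzyl ethers intact.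

Step 15
Reactants: 30 the ring C phenol ketone
Product: 31 {4-[2-(4-(benzyloxy)-3-methoxyphenyl)ethyl]-2-methoxy-6-(methoxymethoxy)phenyl}{4-(benzyloxy)-2-[2-(3-(benzyloxy)phenyl)ethyl]-6-methoxyphenyl}methanone
Conditions: BnBr, K2CO3, DMF, rt
Reagents that add atoms: benzyl bromide, BrCc1ccccc1
Why: Williamson etherification of the only free hydroxyl masks the para-acyl phenol, which would otherwise become a vinylogous carboxylate and deactivate the ketone towards hydride.

Step 16
Reactants: 31 the tris(benzyl ether) ketone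
Product: 32 {4-[2-(4-(benzyloxy)-3-methoxyphenyl)ethyl]-2-methoxy-6-(methoxymethoxy)phenyl}{4-(benzyloxy)-2-[2-(3-(benzyloxy)phenyl)ethyl]-6-methoxyphenyl}methanol (racemic)
Conditions: LiAlH4, THF, 0 °C to reflux; Fieser work-up
Reagents that add atoms: none
Why: LiAlH4 is small and reactive enough to deliver hydride to the tetra-ortho-substituted benzophenone carbonyl (hydride reduction), giving the benzhydrol as a racemate whose stereocentre is removed in the next step.

Step 17
Reactants: 32 the benzhydrol
Product: 34 5-[2-(4-(benzyloxy)-3-methoxyphenyl)ethyl]-2-({4-(benzyloxy)-2-[2-(3-(benzyloxy)phenyl)ethyl]-6-methoxyphenyl}methyl)-3-methoxyphenol, via MOM-protected diarylmethane 33 (not isolated)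
Conditions: Et3SiH (6 equiv), TFA, CH2Cl2, 0 °C to rt
Reagents that add atoms: none
Why: In this ionic hydrogenation TFA ionises the doubly benzylic alcohol to a cation stabilised by ortho and para oxygen on both rings, triethylsilane delivers hydride to it, and the same acid then cleaves the aryl MOM acetal while the silane reduces the methoxymethyl cation so that it cannot alkylate the electron-rich rings.

Step 18
Reactants: 34 the tris(benzyl ether) diarylmethane
Product: 35 2-{[4-hydroxy-2-[2-(3-hydroxyphenyl)ethyl]-6-methoxyphenyl]methyl}-5-[2-(4-hydroxy-3-methoxyphenyl)ethyl]-3-methoxyphenol (target, CNP0078999.0)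
Conditions: H2 (1 atm), 10% Pd/C, EtOAc/MeOH, rt
Reagents that add atoms: none
Why: Palladium-catalysed hydrogenolysis cleaves the three benzylic C–O bonds of the aryl benzyl ethers and leaves the aryl methyl ethers, the free phenol and the diarylmethane untouched.

**Compound list**

1 | 4-(benzyloxy)-3-methoxybenzaldehyde | COc1cc(C=O)ccc1OCc1ccccc1 | starting material
2 | [4-(benzyloxy)-3-methoxyphenyl]methanol | COc1cc(CO)ccc1OCc1ccccc1 | intermediate
3 | {[4-(benzyloxy)-3-methoxyphenyl]methyl}triphenylphosphonium bromide | COc1cc(C[P+](c2ccccc2)(c2ccccc2)c2ccccc2)ccc1OCc1ccccc1.[Br-] | intermediate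
4 | 3-hydroxy-5-methoxybenzaldehyde | COc1cc(O)cc(C=O)c1 | starting material
5 | 3-methoxy-5-(methoxymethoxy)benzaldehyde | COCOc1cc(C=O)cc(OC)c1 | intermediate
6 | [4-(benzyloxy)-3-methoxybenzylidene]triphenylphosphorane (ylide, not isolated) | COc1cc(C=P(c2ccccc2)(c2ccccc2)c2ccccc2)ccc1OCc1ccccc1 | intermediate
7 | 1-(benzyloxy)-2-methoxy-4-{2-[3-methoxy-5-(methoxymethoxy)phenyl]ethenyl}benzene, E/Z mixture | COCOc1cc(C=Cc2ccc(OCc3ccccc3)c(OC)c2)cc(OC)c1 | intermediate
8 | 1-(benzyloxy)-2-methoxy-4-{2-[3-methoxy-5-(methoxymethoxy)phenyl]ethyl}benzene | COCOc1cc(CCc2ccc(OCc3ccccc3)c(OC)c2)cc(OC)c1 | intermediate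
9 | [3-(benzyloxy)phenyl]methanol | OCc1cccc(OCc2ccccc2)c1 | starting material
10 | 1-(benzyloxy)-3-(bromomethyl)benzene | BrCc1cccc(OCc2ccccc2)c1 | intermediate
11 | trimethyl(prop-1-yn-1-yl)silane | CC#C[Si](C)(C)C | starting material
12 | [3-(trimethylsilyl)prop-2-yn-1-yl]lithium (not isolated) | [Li]CC#C[Si](C)(C)C | intermediate
13 | {4-[3-(benzyloxy)phenyl]but-1-yn-1-yl}trimethylsilane | C[Si](C)(C)C#CCCc1cccc(OCc2ccccc2)c1 | intermediate
14 | 1-(benzyloxy)-3-(but-3-yn-1-yl)benzene | C#CCCc1cccc(OCc2ccccc2)c1 | intermediate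
15 | N-methoxy-N-methylcarbamoyl chloride | CON(C)C(=O)Cl | starting material
16 | {4-[3-(benzyloxy)phenyl]but-1-yn-1-yl}lithium (not isolated) | [Li]C#CCCc1cccc(OCc2ccccc2)c1 | intermediate
17 | 5-[3-(benzyloxy)phenyl]-N-methoxy-N-methylpent-2-ynamide | CON(C)C(=O)C#CCCc1cccc(OCc2ccccc2)c1 | intermediate
18 | acetyl chloride | CC(=O)Cl | starting material
19 | 1,1-dichloroethene | C=C(Cl)Cl | starting material
20 | 4,4,4-trichlorobutan-2-one (not isolated) | CC(=O)CC(Cl)(Cl)Cl | intermediate
21 | 4,4-dichlorobut-3-en-2-one | CC(=O)C=C(Cl)Cl | intermediate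
22 | 4,4-dimethoxybut-3-en-2-one | CC(=O)C=C(OC)OC | intermediate
23 | lithium 4,4-dimethoxybuta-1,3-dien-2-olate (not isolated) | [Li]OC(=C)C=C(OC)OC | intermediate
24 | 1,1-dimethoxy-3-(trimethylsilyloxy)buta-1,3-diene | COC(OC)=CC(=C)O[Si](C)(C)C | intermediate
25 | {4-[2-(4-(benzyloxy)-3-methoxyphenyl)ethyl]-2-methoxy-6-(methoxymethoxy)phenyl}lithium (not isolated) | [Li]c1c(OCOC)cc(CCc2ccc(OCc3ccccc3)c(OC)c2)cc1OC | intermediate
26 | lithium alkoxide of the N-methoxy-N-methyl hemiaminal from 25 and 17 (not isolated) | [Li]OC(N(C)OC)(C#CCCc1cccc(OCc2ccccc2)c1)c1c(OCOC)cc(CCc2ccc(OCc3ccccc3)c(OC)c2)cc1OC | intermediate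
27 | 1-{4-[2-(4-(benzyloxy)-3-methoxyphenyl)ethyl]-2-methoxy-6-(methoxymethoxy)phenyl}-5-[3-(benzyloxy)phenyl]pent-2-yn-1-one | COCOc1cc(CCc2ccc(OCc3ccccc3)c(OC)c2)cc(OC)c1C(=O)C#CCCc1cccc(OCc2ccccc2)c1 | intermediate
28 | {aryl}{2-[2-(3-(benzyloxy)phenyl)ethyl]-6,6-dimethoxy-4-(trimethylsilyloxy)cyclohexa-1,4-dien-1-yl}methanone, aryl as in 27 (cycloadduct, not isolated) | COCOc1cc(CCc2ccc(OCc3ccccc3)c(OC)c2)cc(OC)c1C(=O)C1=C(CCc2cccc(OCc3ccccc3)c2)CC(O[Si](C)(C)C)=CC1(OC)OC | intermediate
29 | trimethylsilyl ether of 30 at the ring C hydroxyl (not isolated) | COCOc1cc(CCc2ccc(OCc3ccccc3)c(OC)c2)cc(OC)c1C(=O)c1c(CCc2cccc(OCc3ccccc3)c2)cc(O[Si](C)(C)C)cc1OC | intermediate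
30 | {4-[2-(4-(benzyloxy)-3-methoxyphenyl)ethyl]-2-methoxy-6-(methoxymethoxy)phenyl}{2-[2-(3-(benzyloxy)phenyl)ethyl]-4-hydroxy-6-methoxyphenyl}methanone | COCOc1cc(CCc2ccc(OCc3ccccc3)c(OC)c2)cc(OC)c1C(=O)c1c(CCc2cccc(OCc3ccccc3)c2)cc(O)cc1OC | intermediate
31 | {4-[2-(4-(benzyloxy)-3-methoxyphenyl)ethyl]-2-methoxy-6-(methoxymethoxy)phenyl}{4-(benzyloxy)-2-[2-(3-(benzyloxy)phenyl)ethyl]-6-methoxyphenyl}methanone | COCOc1cc(CCc2ccc(OCc3ccccc3)c(OC)c2)cc(OC)c1C(=O)c1c(CCc2cccc(OCc3ccccc3)c2)cc(OCc2ccccc2)cc1OC | intermediate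
32 | the corresponding diarylmethanol, racemic | COCOc1cc(CCc2ccc(OCc3ccccc3)c(OC)c2)cc(OC)c1C(O)c1c(CCc2cccc(OCc3ccccc3)c2)cc(OCc2ccccc2)cc1OC | intermediate
33 | the corresponding diarylmethane with ring B MOM ether retained (not isolated) | COCOc1cc(CCc2ccc(OCc3ccccc3)c(OC)c2)cc(OC)c1Cc1c(CCc2cccc(OCc3ccccc3)c2)cc(OCc2ccccc2)cc1OC | intermediate
34 | 5-[2-(4-(benzyloxy)-3-methoxyphenyl)ethyl]-2-({4-(benzyloxy)-2-[2-(3-(benzyloxy)phenyl)ethyl]-6-methoxyphenyl}methyl)-3-methoxyphenol | COc1cc(CCc2ccc(OCc3ccccc3)c(OC)c2)cc(O)c1Cc1c(CCc2cccc(OCc3ccccc3)c2)cc(OCc2ccccc2)cc1OC | intermediate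
35 | 2-{[4-hydroxy-2-[2-(3-hydroxyphenyl)ethyl]-6-methoxyphenyl]methyl}-5-[2-(4-hydroxy-3-methoxyphenyl)ethyl]-3-methoxyphenol | COc1cc(CCc2cc(O)c(Cc3c(CCc4cccc(O)c4)cc(O)cc3OC)c(OC)c2)ccc1O | target

**Step count**

Total: 18 steps. Longest linear sequence: 10 steps (1, 2, 4, 5, 13, 14, 15, 16, 17, 18; the ring D branch 6–9 followed by 13–18 is equally long).

**Steps most likely to fail**

Step 14. The cycloaddition may be slow at the β-alkylated ynone, whose carbonyl carries a 2,6-disubstituted aryl group. Hydrolysis or polymerisation of the diene, or open-chain Michael-type addition, could then outrun ring closure. The fallback runs the same benzannulation on an unhindered acetylenic ester and joins ring B afterwards. It sets out from alkyne 14 (with diene 24 and bibenzyl 8) and returns at 32: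
- Lithium acetylide 16 is acylated with methyl chloroformate to methyl 5-[3-(benzyloxy)phenyl]pent-2-ynoate F1.
- Heating F1 with 24 in toluene should give the cycloadduct methyl 2-[2-(3-(benzyloxy)phenyl)ethyl]-6,6-dimethoxy-4-(trimethylsilyloxy)cyclohexa-1,4-diene-1-carboxylate F2.
- F2 aromatises by loss of methanol to methyl 2-[2-(3-(benzyloxy)phenyl)ethyl]-6-methoxy-4-(trimethylsilyloxy)benzoate F3.
- K2CO3/MeOH converts F3 into methyl 2-[2-(3-(benzyloxy)phenyl)ethyl]-4-hydroxy-6-methoxybenzoate F4.
- Benzylation (BnBr, K2CO3, DMF) gives methyl 4-(benzyloxy)-2-[2-(3-(benzyloxy)phenyl)ethyl]-6-methoxybenzoate F5.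
- LiAlH4 reduces F5 to {4-(benzyloxy)-2-[2-(3-(benzyloxy)phenyl)ethyl]-6-methoxyphenyl}methanol F6.
- MnO2 in CH2Cl2 oxidises F6 to 4-(benzyloxy)-2-[2-(3-(benzyloxy)phenyl)ethyl]-6-methoxybenzaldehyde F7.
- Aryllithium 25, generated from 8 as in step 13, adds to F7 at –78 °C to give benzhydrol 32 directly. Steps 15 and 16 are then not needed.

Step 13. Acyl transfer to the hindered aryllithium may be incomplete. On collapse of the tetrahedral adduct, the liberated N,O-dimethylhydroxylamine or a second equivalent of aryllithium could add in conjugate fashion to the ynone. The fallback uses a small electrophile first and sets the ketone oxidation level afterwards. It sets out from 8 and 14 and returns at 27: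
- Aryllithium 25 is quenched with DMF to give 4-[2-(4-(benzyloxy)-3-methoxyphenyl)ethyl]-2-methoxy-6-(methoxymethoxy)benzaldehyde F8.
- Lithium acetylide 16 (from 14, n-BuLi, THF, –78 °C) adds to F8 to give the racemic propargylic alcohol 1-{4-[2-(4-(benzyloxy)-3-methoxyphenyl)ethyl]-2-methoxy-6-(methoxymethoxy)phenyl}-5-[3-(benzyloxy)phenyl]pent-2-yn-1-ol F9.
- MnO2 in CH2Cl2 oxidises the benzylic, propargylic alcohol F9 to ynone 27.

Step 16. Hydride delivery may stall at the tetra-ortho-substituted carbonyl. The forcing conditions then needed, and the strong acid of step 17, invite ether cleavage and acid-induced loss of an aryl group from the bridge. The fallback uses an electrophilic reductant. It sets out from 31 and returns at 34: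
- BH3·SMe2 in THF at reflux coordinates to the carbonyl oxygen, and the electron-rich benzhydryl borate ionises and is reduced a second time, so the ketone should go directly to the diarylmethane 33, here isolated.
- HCl in MeOH at rt then removes the MOM group to give 34.
- No compound outside the compound list is made.

**Further compounds**

F1 | step 14 | methyl 5-[3-(benzyloxy)phenyl]pent-2-ynoate | COC(=O)C#CCCc1cccc(OCc2ccccc2)c1
F2 | step 14 | methyl 2-[2-(3-(benzyloxy)phenyl)ethyl]-6,6-dimethoxy-4-(trimethylsilyloxy)cyclohexa-1,4-diene-1-carboxylate | COC(=O)C1=C(CCc2cccc(OCc3ccccc3)c2)CC(O[Si](C)(C)C)=CC1(OC)OC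
F3 | step 14 | methyl 2-[2-(3-(benzyloxy)phenyl)ethyl]-6-methoxy-4-(trimethylsilyloxy)benzoate | COC(=O)c1c(CCc2cccc(OCc3ccccc3)c2)cc(O[Si](C)(C)C)cc1OC
F4 | step 14 | methyl 2-[2-(3-(benzyloxy)phenyl)ethyl]-4-hydroxy-6-methoxybenzoate | COC(=O)c1c(CCc2cccc(OCc3ccccc3)c2)cc(O)cc1OC
F5 | step 14 | methyl 4-(benzyloxy)-2-[2-(3-(benzyloxy)phenyl)ethyl]-6-methoxybenzoate | COC(=O)c1c(CCc2cccc(OCc3ccccc3)c2)cc(OCc2ccccc2)cc1OC
F6 | step 14 | {4-(benzyloxy)-2-[2-(3-(benzyloxy)phenyl)ethyl]-6-methoxyphenyl}methanol | OCc1c(CCc2cccc(OCc3ccccc3)c2)cc(OCc2ccccc2)cc1OC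
F7 | step 14 | 4-(benzyloxy)-2-[2-(3-(benzyloxy)phenyl)ethyl]-6-methoxybenzaldehyde | O=Cc1c(CCc2cccc(OCc3ccccc3)c2)cc(OCc2ccccc2)cc1OC
F8 | step 13 | 4-[2-(4-(benzyloxy)-3-methoxyphenyl)ethyl]-2-methoxy-6-(methoxymethoxy)benzaldehyde | COCOc1cc(CCc2ccc(OCc3ccccc3)c(OC)c2)cc(OC)c1C=O
F9 | step 13 | 1-{4-[2-(4-(benzyloxy)-3-methoxyphenyl)ethyl]-2-methoxy-6-(methoxymethoxy)phenyl}-5-[3-(benzyloxy)phenyl]pent-2-yn-1-ol (racemic) | COCOc1cc(CCc2ccc(OCc3ccccc3)c(OC)c2)cc(OC)c1C(O)C#CCCc1cccc(OCc2ccccc2)c1
F0 | step 16 | none | none
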